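**Strategy.** The flavanone is disconnected across ring C at C3–C4 and O1–C2. O1, C8a, C4a and C4 are the phenol oxygen, two ring carbons and the formyl carbon of a ring-A salicylaldehyde; C2–C3 is the vinyl group of 3,4-dimethoxystyrene. A chiral-acid-catalysed oxa-[4+2] joins them in one operation, closing ring C and setting C2 as S; oxidation at C4 and desilylation finish the synthesis. The precursor is 5-geranyl-2-hydroxy-4,6-bis(TBS-oxy)benzaldehyde. It is reached from resorcinol by ortho-lithiation/geranylation, sterically directed C–H borylation–oxidation and magnesium-mediated ortho-formylation, so the three ring-A oxygens never have to be differentiated.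

Key step: step 7

Remark: geranyl = (2E)-3,7-dimethylocta-2,6-dien-1-yl, TBS = tert-butyldimethylsilyl, MOM = methoxymethyl; compounds 13–15 use flavan numbering.
Remark: lithiation is done on MOM ethers because an aryllithium next to an aryl silyl ether undergoes retro-Brook silyl migration; the third ring-A oxygen is added afterwards at the only unhindered C–H, because a geranylphloroglucinol cannot be silylated selectively on the two chain-flanking hydroxyls.
Remark: TBS ethers are kept on O5 and O7 for the key step: they tolerate anhydrous Brønsted acid, donate less than alkyl ethers, block both competing phenols, and come off with buffered fluoride.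
Assumption: the sense of induction of the confined acid cannot be predicted with certainty; the catalyst enantiomer that delivers 2S is taken after a short screen.

**Step 1**
Reactants: 1 resorcinol
Product: 2 1,3-bis(methoxymethoxy)benzene
Conditions: NaH (2.4 equiv), MOMCl (2.4 equiv), DMF, 0 °C → rt
Reagents that add atoms: chloromethyl methyl ether, COCCl
Why: Williamson-type O-alkylation of the bis-phenoxide with the reactive α-chloro ether installs two acetal groups that serve as strong ortho-directing groups for the next step.

**Step 2**
Reactants: 2 1,3-bis(methoxymethoxy)benzene; 3 geranyl bromide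
Product: 5 2-geranyl-1,3-bis(methoxymethoxy)benzene, via 2-lithio-1,3-bis(methoxymethoxy)benzene 4 (not isolated)
Conditions: n-BuLi (1.1 equiv), THF, 0 °C; CuI (10 mol%), then 3, −78 °C → rt
Reagents that add atoms: none
Why: Directed ortho-metalation takes place at C2, the position flanked by both OMOM groups, and copper-catalysed SN2 allylic substitution of the primary bromide should transfer the chain with its E-alkene intact.

**Step 3**
Reactants: 5 2-geranyl-1,3-bis(methoxymethoxy)benzene
Product: 6 2-geranylresorcinol
Conditions: HCl (2 M in MeOH), rt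
Reagents that add atoms: none
Why: Acid-catalysed acetal methanolysis proceeds through an oxocarbenium ion far faster than the trisubstituted alkenes are protonated at room temperature, so the chain should not cyclise onto the phenols.

**Step 4**
Reactants: 6 2-geranylresorcinol
Product: 7 2-geranyl-1,3-bis(tert-butyldimethylsilyloxy)benzene
Conditions: TBSCl (2.5 equiv), imidazole (5 equiv), DMF, rt
Reagents that add atoms: tert-butyldimethylsilyl chloride, CC(C)(C)[Si](C)(C)Cl
Why: Imidazole-promoted O-silylation of the two equivalent phenols gives the groups that later shield C4/C6 in the borylation and block O5/O7 in the key step.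

**Step 5**
Reactants: 7 2-geranyl-1,3-bis(tert-butyldimethylsilyloxy)benzene
Product: 9 4-geranyl-3,5-bis(tert-butyldimethylsilyloxy)phenol, via the aryl pinacol boronate 8 (not isolated)
Conditions: [Ir(OMe)(cod)]2 (1.5 mol%), dtbpy (3 mol%), B2pin2 (1.0 equiv), THF, 60 °C; then NMO (4 equiv), THF, 50 °C; aq. work-up
Reagents that add atoms: 4-methylmorpholine N-oxide, C[N+]1([O-])CCOCC1 (supplies the phenol oxygen); bis(pinacolato)diboron, CC1(C)OB(OC1(C)C)B1OC(C)(C)C(C)(C)O1 (supplies the boryl group of 8 only)
Why: Iridium-catalysed C–H borylation is sterically controlled and should take the only aromatic C–H without an ortho substituent (para to the chain), and N-oxide ipso-hydroxylation of the boronate (1,2-aryl shift from boron to oxygen) is neutral and spares the silyl ethers and trisubstituted alkenes.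

**Step 6**
Reactants: 9 4-geranyl-3,5-bis(tert-butyldimethylsilyloxy)phenol
Product: 11 5-geranyl-2-hydroxy-4,6-bis(tert-butyldimethylsilyloxy)benzaldehyde, via the magnesium salt of the ortho-hydroxymethyl phenol 10 (not isolated)
Conditions: MgCl2 (2 equiv), Et3N (4 equiv), (CH2O)n (6 equiv), MeCN, 80 °C
Reagents that add atoms: formaldehyde (as paraformaldehyde), C=O
Why: In this magnesium-mediated ortho-formylation (Casnati–Skattebøl) the magnesium phenoxide is hydroxymethylated at one of its two equivalent ortho positions and the benzylic alkoxide is oxidised in situ by Oppenauer-type hydride transfer to a second formaldehyde, all under non-acidic conditions.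

**Step 7**
Reactants: 11 5-geranyl-2-hydroxy-4,6-bis(tert-butyldimethylsilyloxy)benzaldehyde; 12 3,4-dimethoxystyrene
Product: 13 (2S,4S)-6-geranyl-5,7-bis(tert-butyldimethylsilyloxy)-3',4'-dimethoxyflavan-4-ol (2,4-cis)
Conditions: confined chiral imidodiphosphorimidate Brønsted acid (5 mol%, enantiomer giving 2S), 12 (1.5 equiv, slow addition), toluene, −40 °C
Reagents that add atoms: none
Why: Proposed new method: the confined acid protonates the hydrogen-bonded formyl group of 11 to a hydroxybenzylic cation that is an O-protonated ortho-quinone methide in resonance; the CH2 terminus of the electron-rich styrene 12 bonds to C4 and the developing 3,4-dimethoxybenzylic cation is captured inside the ion pair by the ortho phenol oxygen, i.e. a concerted but asynchronous inverse-demand oxa-[4+2] (in the stepwise limit a Prins addition followed by 6-exo-trig O-alkylation of the quinoid cation). The closest known reaction types are chiral N-triflyl phosphoramide-catalysed [4+2] cycloadditions of in-situ generated ortho-quinone methides with styrenes to 2-arylchromans and confined-acid-catalysed asymmetric Prins reactions of aryl aldehydes with styrenes; new is the use of a salicylaldehyde itself as the four-atom component, so that C4 emerges as a carbinol. Ring C is closed as a six-membered pyran in the [4+2] mode, the regiochemistry following from the polarity of both partners (nucleophilic CH2 to electrophilic C4, cationic benzylic C2 to O1). C2 is controlled by the chiral counter-anion, which binds the cation through hydrogen bonds to the carbonyl and phenol oxygens and leaves one face of the heterodiene open, while C4 should follow from the endo-type approach that places aryl and hydroxyl cis and is removed in step 8 in any case. The step needs chemoselectivity for the styrene over the two trisubstituted side-chain alkenes, which its far higher nucleophilicity provides, and ring closure through the C8a oxygen only, which the silyl ethers on O5 and O7 secure while also preventing chroman formation with the side chain and damping donation into C4. Low temperature, a non-polar solvent and slow addition of 12 should limit ionisation of the new C4 carbinol, re-opening at C2 and cationic oligomerisation of the styrene.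

**Step 8**
Reactants: 13 (2S,4S)-6-geranyl-5,7-bis(tert-butyldimethylsilyloxy)-3',4'-dimethoxyflavan-4-ol
Product: 14 (2S)-6-geranyl-5,7-bis(tert-butyldimethylsilyloxy)-3',4'-dimethoxyflavanone
Conditions: Dess–Martin periodinane (1.3 equiv), NaHCO3, CH2Cl2, 0 °C → rt
Reagents that add atoms: none
Why: Dess–Martin oxidation under bicarbonate buffer is neither acidic enough to ionise C4 nor basic enough to open ring C, so it should remove the C4 stereocentre (either epimer converges) and leave C2 untouched.

**Step 9**
Reactants: 14 (2S)-6-geranyl-5,7-bis(tert-butyldimethylsilyloxy)-3',4'-dimethoxyflavanone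
Product: 15 (2S)-6-geranyl-5,7-dihydroxy-3',4'-dimethoxyflavanone (CNP0268555.1)
Conditions: TBAF/AcOH (1:1, 3 equiv), THF, 0 °C
Reagents that add atoms: none
Why: Fluoride-mediated desilylation of the two aryl silyl ethers with acetic acid buffering keeps the phenoxide concentration low, which should prevent the retro-oxa-Michael ring opening that would racemise C2 of a 5-hydroxyflavanone.

**Compound list**

1 | resorcinol | Oc1cccc(O)c1 | starting material
2 | 1,3-bis(methoxymethoxy)benzene | COCOc1cccc(OCOC)c1 | intermediate
3 | geranyl bromide, (2E)-1-bromo-3,7-dimethylocta-2,6-diene | CC(C)=CCC/C(C)=C/CBr | starting material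
4 | 2-lithio-1,3-bis(methoxymethoxy)benzene (not isolated) | [Li]c1c(OCOC)cccc1OCOC | intermediate
5 | 2-geranyl-1,3-bis(methoxymethoxy)benzene | COCOc1cccc(OCOC)c1C/C=C(\C)CCC=C(C)C | intermediate
6 | 2-geranylresorcinol | Oc1cccc(O)c1C/C=C(\C)CCC=C(C)C | intermediate
7 | 2-geranyl-1,3-bis(tert-butyldimethylsilyloxy)benzene | CC(C)(C)[Si](C)(C)Oc1cccc(O[Si](C)(C)C(C)(C)C)c1C/C=C(\C)CCC=C(C)C | intermediate
8 | 2-[4-geranyl-3,5-bis(tert-butyldimethylsilyloxy)phenyl]-4,4,5,5-tetramethyl-1,3,2-dioxaborolane (not isolated) | CC1(C)OB(OC1(C)C)c1cc(O[Si](C)(C)C(C)(C)C)c(C/C=C(\C)CCC=C(C)C)c(O[Si](C)(C)C(C)(C)C)c1 | intermediate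
9 | 4-geranyl-3,5-bis(tert-butyldimethylsilyloxy)phenol | Oc1cc(O[Si](C)(C)C(C)(C)C)c(C/C=C(\C)CCC=C(C)C)c(O[Si](C)(C)C(C)(C)C)c1 | intermediate
10 | 4-geranyl-2-(hydroxymethyl)-3,5-bis(tert-butyldimethylsilyloxy)phenol (formed as its magnesium salt, not isolated) | OCc1c(O)cc(O[Si](C)(C)C(C)(C)C)c(C/C=C(\C)CCC=C(C)C)c1O[Si](C)(C)C(C)(C)C | intermediate
11 | 5-geranyl-2-hydroxy-4,6-bis(tert-butyldimethylsilyloxy)benzaldehyde | O=Cc1c(O)cc(O[Si](C)(C)C(C)(C)C)c(C/C=C(\C)CCC=C(C)C)c1O[Si](C)(C)C(C)(C)C | intermediate
12 | 3,4-dimethoxystyrene | C=Cc1ccc(OC)c(OC)c1 | starting material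
13 | (2S,4S)-6-geranyl-5,7-bis(tert-butyldimethylsilyloxy)-3',4'-dimethoxyflavan-4-ol (2,4-cis) | COc1ccc([C@@H]2C[C@H](O)c3c(cc(O[Si](C)(C)C(C)(C)C)c(C/C=C(\C)CCC=C(C)C)c3O[Si](C)(C)C(C)(C)C)O2)cc1OC | intermediate
14 | (2S)-6-geranyl-5,7-bis(tert-butyldimethylsilyloxy)-3',4'-dimethoxyflavanone | COc1ccc([C@@H]2CC(=O)c3c(cc(O[Si](C)(C)C(C)(C)C)c(C/C=C(\C)CCC=C(C)C)c3O[Si](C)(C)C(C)(C)C)O2)cc1OC | intermediate
15 | (2S)-6-geranyl-5,7-dihydroxy-3',4'-dimethoxyflavanone | COc1ccc([C@@H]2CC(=O)c3c(cc(O)c(C/C=C(\C)CCC=C(C)C)c3O)O2)cc1OC | target

**Totals.** Total step count: 9. Longest linear sequence: 9 steps (1 → 15); 3 and 12 are purchased.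

**Steps most likely to fail**

Step 7 (proposed new method). The acid that activates the aldehyde may also ionise the new C4 carbinol, leading to elimination or self-condensation through the electron-rich ring A. The styrene may oligomerise cationically, and facial control at C2 may be poor or eroded by reversible C2–O1 heterolysis. The fallback uses known chemistry only, sets out from 11 and rejoins at 14. Methylmagnesium bromide (THF, −78 → 0 °C) should add to the aldehyde to give racemic 1-[5-geranyl-2-hydroxy-4,6-bis(tert-butyldimethylsilyloxy)phenyl]ethanol F1. MnO2 (CH2Cl2) should oxidise it to 1-[5-geranyl-2-hydroxy-4,6-bis(tert-butyldimethylsilyloxy)phenyl]ethanone F2. DMF dimethyl acetal (toluene, 80 °C) should convert this into the enaminone (E)-3-(dimethylamino)-1-[5-geranyl-2-hydroxy-4,6-bis(tert-butyldimethylsilyloxy)phenyl]prop-2-en-1-one F3, which should close on silica gel or with TMSCl, losing dimethylamine, to 6-geranyl-5,7-bis(tert-butyldimethylsilyloxy)-4H-chromen-4-one F4. Pd(OCOCF3)2/chiral pyridine-oxazoline-catalysed asymmetric conjugate addition of (3,4-dimethoxyphenyl)boronic acid (OB(O)c1ccc(OC)c(OC)c1) to F4 (NH4PF6, H2O, 1,2-dichloroethane, 60 °C; ligand enantiomer chosen for 2S) should then give 14, and step 9 follows.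

Step 5. The side-chain alkenes may interfere with the iridium catalyst (hydroboration by the pinacolborane formed, vinylic or allylic borylation, alkene isomerisation), or borylation may be slow on the crowded arene. The fallback brings the third oxygen in with the starting material instead of creating it by C–H oxidation; it sets out from geranyl bromide 3 and rejoins at 9. Commercial phloroglucinol (Oc1cc(O)cc(O)c1) should be C-geranylated with 3 (DBU, THF; or, more cleanly, through its tris-MOM ether by the protocol of steps 1–3) to give 2-geranylphloroglucinol F5. TBSCl/imidazole should give 2-geranyl-1,3,5-tris(tert-butyldimethylsilyloxy)benzene F6. One equivalent of TBAF at −78 °C should preferentially remove the silyl ether para to the chain, the only one without an ortho substituent, giving 9. The steric bias is modest, so over- and under-cleaved material would be resilylated and recycled.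

Step 6. Formylation has to occur next to a bulky silyloxy group, and the hot, basic magnesium medium may cause slow conversion or partial loss of an aryl silyl ether. The fallback separates C–C bond formation from oxidation; it sets out from 9 and rejoins at 11. Phenylboronic acid and paraformaldehyde (cat. propionic acid, toluene, reflux, water removal) should template an ortho-specific hydroxymethylation and give 6-geranyl-2-phenyl-5,7-bis(tert-butyldimethylsilyloxy)-4H-1,3,2-benzodioxaborinine F7. Transesterification with propane-1,3-diol should release the ortho-hydroxymethyl phenol 10, isolated this time. Activated MnO2 (CH2Cl2, rt) should oxidise the benzylic alcohol to 11.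

**Further compounds**

F1 | step 7 | 1-[5-geranyl-2-hydroxy-4,6-bis(tert-butyldimethylsilyloxy)phenyl]ethanol (racemic) | CC(O)c1c(O)cc(O[Si](C)(C)C(C)(C)C)c(C/C=C(\C)CCC=C(C)C)c1O[Si](C)(C)C(C)(C)C
F2 | step 7 | 1-[5-geranyl-2-hydroxy-4,6-bis(tert-butyldimethylsilyloxy)phenyl]ethanone | CC(=O)c1c(O)cc(O[Si](C)(C)C(C)(C)C)c(C/C=C(\C)CCC=C(C)C)c1O[Si](C)(C)C(C)(C)C
F3 | step 7 | (E)-3-(dimethylamino)-1-[5-geranyl-2-hydroxy-4,6-bis(tert-butyldimethylsilyloxy)phenyl]prop-2-en-1-one | CN(C)/C=C/C(=O)c1c(O)cc(O[Si](C)(C)C(C)(C)C)c(C/C=C(\C)CCC=C(C)C)c1O[Si](C)(C)C(C)(C)C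
F4 | step 7 | 6-geranyl-5,7-bis(tert-butyldimethylsilyloxy)-4H-chromen-4-one | O=c1ccoc2cc(O[Si](C)(C)C(C)(C)C)c(C/C=C(\C)CCC=C(C)C)c(O[Si](C)(C)C(C)(C)C)c12
F5 | step 5 | 2-geranylphloroglucinol | Oc1cc(O)c(C/C=C(\C)CCC=C(C)C)c(O)c1
F6 | step 5 | 2-geranyl-1,3,5-tris(tert-butyldimethylsilyloxy)benzene | CC(C)(C)[Si](C)(C)Oc1cc(O[Si](C)(C)C(C)(C)C)c(C/C=C(\C)CCC=C(C)C)c(O[Si](C)(C)C(C)(C)C)c1
F7 | step 6 | 6-geranyl-2-phenyl-5,7-bis(tert-butyldimethylsilyloxy)-4H-1,3,2-benzodioxaborinine | c1ccccc1B1OCc2c(O1)cc(O[Si](C)(C)C(C)(C)C)c(C/C=C(\C)CCC=C(C)C)c2O[Si](C)(C)C(C)(C)C
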